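**Retrosynthetic overview**
1. Target 12 ⇒ dearomative gem‑diprenylation (2 × prenyl bromide) of the aromatic acylphloroglucinol diol 9 at its only free ring carbon (last step).
2. 9 ⇒ N–O cleavage of 8. 8 ⇒ aryl–C1′ bond by chelation‑controlled ortho‑hydroxyalkylation of phlorisobutyrophenone 3 (as its magnesium phenoxide) with the (S)‑α‑aminoxy aldehyde 6, which sets C1′.
3. 6 ⇒ isovaleraldehyde + nitrosobenzene by D‑proline‑catalysed α‑aminoxylation, which sets C2′, the first stereocentre, from achiral materials.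
4. 3 ⇒ phloroglucinol + isobutyryl chloride (Friedel–Crafts acylation).
5. Rings: none is built. The single six‑membered carbocycle is bought as phloroglucinol and dearomatised in the final step.

Assumption: the SMILES shows one enol tautomer of a β‑triketone (all tautomers are the same compound), and its two descriptors correspond to (1S,2S), i.e. the syn (threo) diol.

**Step 1**
Reactants: 1 phloroglucinol; 2 isobutyryl chloride
Product: 3 phlorisobutyrophenone, 2‑methyl‑1‑(2,4,6‑trihydroxyphenyl)propan‑1‑one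
Conditions: AlCl3 (3 equiv), PhNO2/CH2Cl2, 0 → 50 °C; ice/aq HCl work‑up
Reagents that add atoms: none
Why: Friedel–Crafts C‑acylation of a very electron‑rich arene, which stops at mono‑acylation because the acyl group, hydrogen‑bonded to both ortho hydroxyls, deactivates the ring; no stereocentre.

**Step 2**
Reactants: 3 phlorisobutyrophenone; 4 isovaleraldehyde (3‑methylbutanal); 5 nitrosobenzene
Product: 8 1‑{2,4,6‑trihydroxy‑3‑[(1S,2S)‑1‑hydroxy‑3‑methyl‑2‑(phenylaminooxy)butyl]phenyl}‑2‑methylpropan‑1‑one, via (S)‑2‑anilinooxy‑3‑methylbutanal 6 (not isolated), via bromomagnesium phenoxide 7 (not isolated)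
Conditions: (i) 4 (1.2 equiv), 5 (1.0 equiv), D‑proline (10 mol %), CHCl3, 4 °C, 3 h, cold filtration; (ii) 3 (2.0 equiv), EtMgBr (2.0 equiv), Et2O then CH2Cl2, 0 °C; (iii) solution of 6 into 7, −40 → 0 °C; cold 0.5 M HCl
Reagents that add atoms: none
Why: Proposed new method: a telescoped organocatalytic α‑aminoxylation/chelation‑controlled phenoxide ortho‑hydroxyalkylation, in which D‑proline enamine catalysis (the known O‑selective nitroso aldol through a hydrogen‑bonded Houk–List transition state, >97% ee expected for this aldehyde) sets C2′ as (S) in 6, and the never‑isolated α‑aminoxy aldehyde is then captured by phenoxide 7, whose magnesium binds the aldehyde C=O and the α‑oxygen of the O–N group in a five‑membered Cram chelate so that the ortho ring carbon is delivered through a six‑membered cyclic transition state to the aldehyde face anti to the isopropyl group, giving the syn (1S,2S) carbinol after rearomatisation; the closest known reactions are the syn‑selective ortho‑hydroxyalkylation of bromomagnesium phenoxides with α‑alkoxy aldehydes and the in‑situ interception of proline‑derived α‑aminoxy aldehydes by allyl‑metal or phosphonate reagents, neither shown for an α‑aminoxy aldehyde with a phenoxide or for an acylphloroglucinol.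

**Step 3**
Reactants: 8 the anilinooxy adduct
Product: 9 1‑{3‑[(1S,2S)‑1,2‑dihydroxy‑3‑methylbutyl]‑2,4,6‑trihydroxyphenyl}‑2‑methylpropan‑1‑one
Conditions: Zn dust (5 equiv), AcOH/THF 1:4, 0 °C → rt, 1 h
Reagents that add atoms: none
Why: Dissolving‑metal reductive cleavage of the weak N–O bond of an O‑alkyl‑N‑arylhydroxylamine (the standard unmasking of proline aminoxylation products), which leaves both C–O bonds and therefore both stereocentres untouched and does not reduce the hydrogen‑bonded aryl ketone.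

**Step 4**
Reactants: 9 the aromatic diol; 10 prenyl bromide (1‑bromo‑3‑methylbut‑2‑ene)
Product: 12 4‑[(1S,2S)‑1,2‑dihydroxy‑3‑methylbutyl]‑3,5‑dihydroxy‑2‑(2‑methylpropanoyl)‑6,6‑bis(3‑methylbut‑2‑enyl)cyclohexa‑2,4‑dien‑1‑one (target), via 3‑prenyl acylphloroglucinol diol 11 (not isolated)
Conditions: 10 (2.2 equiv), 10% aq KOH (3 equiv), 0 °C, N2; then cold 1 M HCl to pH 3
Reagents that add atoms: none
Why: Dearomative gem‑C‑prenylation (the lupulone‑type alkylation of acylphloroglucinols): in water the phenoxide alkylates on carbon, the only unsubstituted ring carbon takes the first prenyl group and then, being less hindered than the carbon bearing the branched diol chain, the second, which locks the ring as the enolised β‑triketone; no stereocentre is formed and the two carbinol centres are not epimerisable under these conditions.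

**Compound list**
1 | phloroglucinol (benzene‑1,3,5‑triol) | Oc1cc(O)cc(O)c1 | starting material
2 | isobutyryl chloride (2‑methylpropanoyl chloride) | CC(C)C(=O)Cl | starting material
3 | phlorisobutyrophenone, 2‑methyl‑1‑(2,4,6‑trihydroxyphenyl)propan‑1‑one | CC(C)C(=O)c1c(O)cc(O)cc1O | intermediate
4 | isovaleraldehyde (3‑methylbutanal) | CC(C)CC=O | starting material
5 | nitrosobenzene | O=Nc1ccccc1 | starting material
6 | (2S)‑3‑methyl‑2‑(phenylaminooxy)butanal | O=C[C@@H](ONc1ccccc1)C(C)C | intermediate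
7 | bromomagnesium 3,5‑dihydroxy‑4‑(2‑methylpropanoyl)phenoxide | CC(C)C(=O)c1c(O)cc(O[Mg]Br)cc1O | intermediate
8 | 1‑{2,4,6‑trihydroxy‑3‑[(1S,2S)‑1‑hydroxy‑3‑methyl‑2‑(phenylaminooxy)butyl]phenyl}‑2‑methylpropan‑1‑one | CC(C)C(=O)c1c(O)cc(O)c([C@H](O)[C@@H](ONc2ccccc2)C(C)C)c1O | intermediate
9 | 1‑{3‑[(1S,2S)‑1,2‑dihydroxy‑3‑methylbutyl]‑2,4,6‑trihydroxyphenyl}‑2‑methylpropan‑1‑one | CC(C)C(=O)c1c(O)cc(O)c([C@H](O)[C@@H](O)C(C)C)c1O | intermediate
10 | prenyl bromide (1‑bromo‑3‑methylbut‑2‑ene) | CC(C)=CCBr | starting material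
11 | 1‑{3‑[(1S,2S)‑1,2‑dihydroxy‑3‑methylbutyl]‑2,4,6‑trihydroxy‑5‑(3‑methylbut‑2‑enyl)phenyl}‑2‑methylpropan‑1‑one | CC(C)C(=O)c1c(O)c(CC=C(C)C)c(O)c([C@H](O)[C@@H](O)C(C)C)c1O | intermediate
12 | 4‑[(1S,2S)‑1,2‑dihydroxy‑3‑methylbutyl]‑3,5‑dihydroxy‑2‑(2‑methylpropanoyl)‑6,6‑bis(3‑methylbut‑2‑enyl)cyclohexa‑2,4‑dien‑1‑one | CC(C)=CCC1(CC=C(C)C)C(=O)C(C(=O)C(C)C)=C(O)C([C@H](O)[C@@H](O)C(C)C)=C1O | target

**Total step count:** 4. **Longest linear sequence:** 4 steps (1 → 3 → 8 → 9 → 12); the aldehyde arm 4 + 5 → 6 is generated inside step 2.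

**Steps most likely to fail, with fallbacks**

Step 2, the proposed new step, is the most exposed. The aminoxy aldehyde 6 may racemise or lose aniline under the basic phenoxide, the N–O oxygen may chelate magnesium too weakly for a useful syn:anti ratio, and double addition to 3 is possible. The fallback uses known chemistry only, sets out from 4 and 5 (with 3 and its phenoxide 7 as before) and comes back to the route at 9. The D‑proline aminoxylation is run as in step 2 but quenched in the flask with NaBH4/EtOH to give (2S)‑3‑methyl‑2‑(phenylaminooxy)butan‑1‑ol F1. Zn/AcOH then gives (2S)‑3‑methylbutane‑1,2‑diol F2. Benzaldehyde dimethyl acetal with catalytic CSA gives (4S)‑4‑isopropyl‑2‑phenyl‑1,3‑dioxolane F3. DIBAL‑H (CH2Cl2, 0 °C) opens the acetal at the less hindered oxygen to (2S)‑2‑benzyloxy‑3‑methylbutan‑1‑ol F4. Dess–Martin oxidation gives (2S)‑2‑benzyloxy‑3‑methylbutanal F5, a purified, configurationally stable α‑alkoxy aldehyde of the class for which the magnesium phenoxide ortho‑hydroxyalkylation is established as syn‑selective. Coupling of F5 with 7 in CH2Cl2 gives 1‑{3‑[(1S,2S)‑2‑benzyloxy‑1‑hydroxy‑3‑methylbutyl]‑2,4,6‑trihydroxyphenyl}‑2‑methylpropan‑1‑one F6, and hydrogenolysis (H2, Pd(OH)2/C, EtOAc) gives 9.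

Step 4 is the second risk. O‑prenylation, alkylation at the chain‑bearing carbon, over‑alkylation of 12, or base‑induced retro‑aldol loss of the free diol chain could erode the yield. The fallback sets out from 9 and comes back at 12, masking the diol before the ring is alkylated. 2,2‑Dimethoxypropane with PPTS in acetone gives the dioxolane 1‑{3‑[(4S,5S)‑5‑isopropyl‑2,2‑dimethyl‑1,3‑dioxolan‑4‑yl]‑2,4,6‑trihydroxyphenyl}‑2‑methylpropan‑1‑one F9. Prenyl bromide in aqueous KOH then alkylates it through the mono‑prenylated acetonide 1‑{3‑[(4S,5S)‑5‑isopropyl‑2,2‑dimethyl‑1,3‑dioxolan‑4‑yl]‑2,4,6‑trihydroxy‑5‑(3‑methylbut‑2‑enyl)phenyl}‑2‑methylpropan‑1‑one F10 (not isolated) to the gem‑diprenyl acetonide 4‑[(4S,5S)‑5‑isopropyl‑2,2‑dimethyl‑1,3‑dioxolan‑4‑yl]‑3,5‑dihydroxy‑2‑(2‑methylpropanoyl)‑6,6‑bis(3‑methylbut‑2‑enyl)cyclohexa‑2,4‑dien‑1‑one F11. The acetonide also makes the neighbouring ring carbon more hindered. Mild hydrolysis (AcOH/H2O 4:1, 40 °C) releases 12.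

Step 3 is the third risk. On the electron‑rich arene 8, acid and zinc could ionise the benzylic alcohol (quinone‑methide formation followed by reduction), or cleavage could stall. The fallback sets out from 8 and comes back at 12 by reversing the order of the last two operations. Compound 8 is prenylated first with 10 in aqueous KOH; the N‑aryl‑O‑alkylhydroxylamine N–H is not deprotonated there and is a poor nucleophile. This passes through the mono‑prenylated arene 1‑{2,4,6‑trihydroxy‑3‑[(1S,2S)‑1‑hydroxy‑3‑methyl‑2‑(phenylaminooxy)butyl]‑5‑(3‑methylbut‑2‑enyl)phenyl}‑2‑methylpropan‑1‑one F7 (not isolated) to 4‑[(1S,2S)‑1‑hydroxy‑3‑methyl‑2‑(phenylaminooxy)butyl]‑3,5‑dihydroxy‑2‑(2‑methylpropanoyl)‑6,6‑bis(3‑methylbut‑2‑enyl)cyclohexa‑2,4‑dien‑1‑one F8. The N–O bond is then cleaved with Zn/AcOH on this dearomatised, far less ionisable triketone to give 12.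

**Further compounds**
F1 | step 2 | (2S)‑3‑methyl‑2‑(phenylaminooxy)butan‑1‑ol | OC[C@@H](ONc1ccccc1)C(C)C
F2 | step 2 | (2S)‑3‑methylbutane‑1,2‑diol | OC[C@@H](O)C(C)C
F3 | step 2 | (4S)‑4‑isopropyl‑2‑phenyl‑1,3‑dioxolane (mixture at C2) | C1OC(c2ccccc2)O[C@H]1C(C)C
F4 | step 2 | (2S)‑2‑benzyloxy‑3‑methylbutan‑1‑ol | OC[C@@H](OCc1ccccc1)C(C)C
F5 | step 2 | (2S)‑2‑benzyloxy‑3‑methylbutanal | O=C[C@@H](OCc1ccccc1)C(C)C
F6 | step 2 | 1‑{3‑[(1S,2S)‑2‑benzyloxy‑1‑hydroxy‑3‑methylbutyl]‑2,4,6‑trihydroxyphenyl}‑2‑methylpropan‑1‑one | CC(C)C(=O)c1c(O)cc(O)c([C@H](O)[C@@H](OCc2ccccc2)C(C)C)c1O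
F7 | step 3 | 1‑{2,4,6‑trihydroxy‑3‑[(1S,2S)‑1‑hydroxy‑3‑methyl‑2‑(phenylaminooxy)butyl]‑5‑(3‑methylbut‑2‑enyl)phenyl}‑2‑methylpropan‑1‑one | CC(C)C(=O)c1c(O)c(CC=C(C)C)c(O)c([C@H](O)[C@@H](ONc2ccccc2)C(C)C)c1O
F8 | step 3 | 4‑[(1S,2S)‑1‑hydroxy‑3‑methyl‑2‑(phenylaminooxy)butyl]‑3,5‑dihydroxy‑2‑(2‑methylpropanoyl)‑6,6‑bis(3‑methylbut‑2‑enyl)cyclohexa‑2,4‑dien‑1‑one | CC(C)=CCC1(CC=C(C)C)C(=O)C(C(=O)C(C)C)=C(O)C([C@H](O)[C@@H](ONc2ccccc2)C(C)C)=C1O
F9 | step 4 | 1‑{3‑[(4S,5S)‑5‑isopropyl‑2,2‑dimethyl‑1,3‑dioxolan‑4‑yl]‑2,4,6‑trihydroxyphenyl}‑2‑methylpropan‑1‑one | CC(C)C(=O)c1c(O)cc(O)c([C@@H]2OC(C)(C)O[C@H]2C(C)C)c1O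
F10 | step 4 | 1‑{3‑[(4S,5S)‑5‑isopropyl‑2,2‑dimethyl‑1,3‑dioxolan‑4‑yl]‑2,4,6‑trihydroxy‑5‑(3‑methylbut‑2‑enyl)phenyl}‑2‑methylpropan‑1‑one | CC(C)C(=O)c1c(O)c(CC=C(C)C)c(O)c([C@@H]2OC(C)(C)O[C@H]2C(C)C)c1O
F11 | step 4 | 4‑[(4S,5S)‑5‑isopropyl‑2,2‑dimethyl‑1,3‑dioxolan‑4‑yl]‑3,5‑dihydroxy‑2‑(2‑methylpropanoyl)‑6,6‑bis(3‑methylbut‑2‑enyl)cyclohexa‑2,4‑dien‑1‑one | CC(C)=CCC1(CC=C(C)C)C(=O)C(C(=O)C(C)C)=C(O)C([C@@H]2OC(C)(C)O[C@H]2C(C)C)=C1O
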